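**Plan**
1. Numbering: C1 is the quaternary carbinol, C7 its CH2OBz carbon, C2 the neighbouring CH–OBz, C3=C4 the alkene, C5 the second CH–OBz, C6 the CH–OH. O1 and O2 lie on one ring face; O5, O6 and C7 lie on the other.
2. Cuts: the three benzoate C–O bonds, then C1–C7 (back to a C1 ketone), then C3=C4 (metathesis), then C2–C3 and C4–C5 (two vinyl additions). This leaves C2–C1–C6–C5 as the four carbons of L-tartrate.
3. Enabling feature: without C7 the cyclohexene is a conduritol E. Its C2 axis, through the midpoints of C1–C6 and C3=C4, makes O1 and O6 homotopic, and C7 is cis to O6. Either oxygen can carry a Si–CH2 unit while the other carbinol becomes the ketone, and the tied CH2 meets C1 only on the O6 face.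
4. Forward order: dioxolane-bearing chain, cyclohexene ring (step 3), dioxolane removed (step 4), temporary five-membered ring O6–Si–C7–C1–C6 (step 7), oxidative opening to C7–OH and C6–OH (step 8), benzoates last.
5. Stereochemistry: C6 (and the sacrificial C1–H centre) comes from L-tartrate, C2 and C5 from Felkin–Anh vinyl transfer, and C1 from the cis ring fusion that the tether enforces.
6. Esters are kept out of the ketone, samarium and peroxide stages. O1 and O6 are capped as silyl ethers while O2 and O5 change from PMB ether to benzoate.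

Key step: step 7

Remark: some CIP descriptors change between intermediates only because substituent priorities change (Si > C > H on oxygen). No centre is inverted once it has been set.

**Step 1**
Reactants: 1 dimethyl 2,3-O-isopropylidene-L-tartrate; 2 vinylmagnesium bromide
Product: 4 (1S,1'S)-1,1'-[(4S,5S)-2,2-dimethyl-1,3-dioxolane-4,5-diyl]bis(prop-2-en-1-ol), via tartraldehyde acetonide 3 (not isolated)
Conditions: i-Bu2AlH (2.1 equiv), toluene, −78 °C; then (CH2=CH)2Zn [from 2 and ZnCl2, THF], −78 °C → rt; aqueous work-up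
Reagents that add atoms: vinylmagnesium bromide 2, C=C[Mg]Br
Why: One-pot partial ester reduction and 1,2-addition: at −78 °C i-Bu2AlH stops at the aluminium hemiacetal of 3, and the non-chelating divinylzinc adds to each aldehyde as it is released in the Felkin–Anh sense, anti to the dioxolane C–O bond, which should set C2 and C5 both as S (anti,anti; the L-manno array), the two identical halves reinforcing each other.

**Step 2**
Reactants: 4 diene diol; 5 4-methoxybenzyl chloride
Product: 6 (4S,5S)-4,5-bis{(1S)-1-[(4-methoxybenzyl)oxy]prop-2-en-1-yl}-2,2-dimethyl-1,3-dioxolane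
Conditions: NaH, 5 (2.5 equiv), Bu4NI (cat.), DMF, 0 °C → rt
Reagents that add atoms: 4-methoxybenzyl chloride 5, COc1ccc(CCl)cc1
Why: Williamson ether synthesis on the two homotopic secondary alkoxides touches no stereocentre and installs ethers that tolerate metathesis, samarium and peroxide, are poor leaving groups beside the later ketone, and can be removed oxidatively in the presence of the alkene.

**Step 3**
Reactants: 6 bis-PMB diene
Product: 7 (3aS,4S,7S,7aS)-4,7-bis[(4-methoxybenzyl)oxy]-2,2-dimethyl-3a,4,7,7a-tetrahydro-1,3-benzodioxole (trans-fused)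
Conditions: second-generation Grubbs catalyst (H2IMes)(PCy3)Cl2Ru=CHPh (3 mol %), CH2Cl2 (0.005 M), 40 °C
Reagents that add atoms: none
Why: Ring-closing metathesis of the two terminal allylic-ether alkenes forms C3=C4 and with it the cyclohexene ring, driven by loss of ethene; the carbene-ligated catalyst is chosen because the new ring is trans-fused to the dioxolane and flanked by two ethers, and no stereocentre takes part.

**Step 4**
Reactants: 7 bicyclic acetonide
Product: 8 (1R,2R,3S,6S)-3,6-bis[(4-methoxybenzyl)oxy]cyclohex-4-ene-1,2-diol (2,5-di-O-PMB conduritol E in the route numbering)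
Conditions: AcOH/H2O (4:1), 50 °C
Reagents that add atoms: none
Why: Acid-catalysed acetal hydrolysis; the strained trans-fused dioxolane opens under conditions mild enough to leave the PMB ethers and the allylic C–O bonds alone, and should give the C2-symmetric diol.

**Step 5**
Reactants: 8 C2-symmetric diol; 9 (bromomethyl)chlorodimethylsilane
Product: 10 (1S,2S,5S,6R)-6-{[(bromomethyl)dimethylsilyl]oxy}-2,5-bis[(4-methoxybenzyl)oxy]cyclohex-3-en-1-ol
Conditions: 9 (1.0 equiv, slow addition), Et3N (1.5 equiv), CH2Cl2, −78 → −20 °C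
Reagents that add atoms: (bromomethyl)chlorodimethylsilane 9, C[Si](C)(Cl)CBr
Why: Silyl ether formation with a chlorosilane and an amine base; because the C2 axis exchanges O1 and O6, silylation at either oxygen (and any later 1,2-silyl shift) gives the same compound 10, slow addition of one equivalent in the cold limits double silylation, and recovered diol and bis-ether can be recycled.

**Step 6**
Reactants: 10 mono(bromomethyl)silyl ether
Product: 11 (2S,5S,6S)-6-{[(bromomethyl)dimethylsilyl]oxy}-2,5-bis[(4-methoxybenzyl)oxy]cyclohex-3-en-1-one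
Conditions: Dess–Martin periodinane (1.3 equiv), pyridine (4 equiv), CH2Cl2, 0 °C → rt; short plug of Et3N-deactivated silica, used at once
Reagents that add atoms: none
Why: Dess–Martin oxidation buffered with pyridine turns the one free secondary alcohol into the ketone under near-neutral, non-enolising conditions, so the labile silyl ether, the α-stereocentres C2 and C6 and the β-alkoxy group at C5 should survive.

**Step 7**
Reactants: 11 α-silyloxy ketone
Product: 13 (3aS,4S,7S,7aS)-4,7-bis[(4-methoxybenzyl)oxy]-2,2-dimethyl-2,3,3a,4,7,7a-hexahydro-1,2-benzoxasilol-3a-ol (cis-fused oxasilolane; C3 = C7, C3a = C1, C7a = C6 of the route numbering), via organosamarium 12 (not isolated)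
Conditions: SmI2 (2.5 equiv, 0.1 M), NiI2 (2 mol %), THF, −78 → 0 °C, 11 added slowly; pH 7 phosphate buffer; crude product carried on
Reagents that add atoms: none
Why: Proposed new method: two single-electron transfers from divalent samarium, the first eased by zerovalent nickel formed from NiI2 that inserts into the silicon-activated CH2–Br bond, should turn 11 into the α-silyl organosamarium 12, whose carbanionic C7 adds to the C1 carbonyl and leaves the trivalent samarium alkoxide of 13. The closest known reaction type is the SmI2 intramolecular Barbier cyclisation of (bromomethyl)dimethylsilyl ethers of β-hydroxy ketones, which closes six-membered rings; new here are the α-silyloxy ketone and the five-membered ring. The 1-oxa-2-silacyclopentane O6–Si–C7–C1–C6 closes in the 5-exo-trig mode, the C=O bond lying outside the new ring. The only new stereocentre, C1, is fixed by the tether: C7 can follow the Bürgi–Dunitz trajectory only from the face that bears a pseudoaxial O6, so the fusion is cis, C7 ends cis to O6, and the C1 hydroxyl ends trans to O6 and cis to O2. The step needs chemoselectivity for C–Br reduction over ketyl formation with expulsion of the oxygen substituent at C2 or C6, and for attack at C1 over attack at the C3=C4 alkene; this should be secured by the absence of a proton source and of HMPA, ether and silyloxy groups instead of esters as potential leaving groups, the nickel co-catalyst, low temperature, and the much shorter reach to C1 than to C4. Neutral work-up keeps the β-hydroxysilane from Peterson elimination.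

**Step 8**
Reactants: 13 oxasilolane
Product: 14 (1R,2S,3S,6S)-1-(hydroxymethyl)-3,6-bis[(4-methoxybenzyl)oxy]cyclohex-4-ene-1,2-diol
Conditions: 30% H2O2, KF, KHCO3, THF/MeOH (1:1), rt
Reagents that add atoms: hydrogen peroxide, OO
Why: Tamao oxidation: fluoride and bicarbonate make silicon hypervalent, hydroperoxide binds, C7 migrates from Si to O and both Si–O bonds then hydrolyse to free C7–OH and C6–OH; these conditions serve for β-hydroxy(alkoxy)silanes in nucleophilic hydroxymethylation, C1 is untouched, and no ester is yet present that could migrate or be cleaved.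

**Step 9**
Reactants: 14 triol; 15 benzoyl chloride
Product: 16 [(1R,2S,5S,6S)-1,6-dihydroxy-2,5-bis[(4-methoxybenzyl)oxy]cyclohex-3-en-1-yl]methyl benzoate
Conditions: 15 (1.05 equiv), pyridine, CH2Cl2, −30 → 0 °C
Reagents that add atoms: benzoyl chloride 15, O=C(Cl)c1ccccc1
Why: Selective acylation: the primary C7 hydroxyl should take up one equivalent of acid chloride in the cold well ahead of the flanked secondary C6 hydroxyl and the tertiary C1 hydroxyl.

**Step 10**
Reactants: 16 C7 monobenzoate
Product: 17 [(1S,2S,5S,6S)-2,5-bis[(4-methoxybenzyl)oxy]-1,6-bis[(triethylsilyl)oxy]cyclohex-3-en-1-yl]methyl benzoate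
Conditions: Et3SiOTf (3.5 equiv), 2,6-lutidine (5 equiv), CH2Cl2, −78 → 0 °C
Reagents that add atoms: triethylsilyl trifluoromethanesulfonate, CC[Si](CC)(CC)OS(=O)(=O)C(F)(F)F
Why: Silylation with a silyl triflate and 2,6-lutidine is strong enough to cap the tertiary O1 as well as O6, which sets O6 apart from O2 and O5 and removes the cis-neighbouring hydroxyls that would otherwise trap the oxidised PMB groups as cyclic acetals in the next step.

**Step 11**
Reactants: 17 bis-TES ether
Product: 18 [(1S,2S,5S,6S)-2,5-dihydroxy-1,6-bis[(triethylsilyl)oxy]cyclohex-3-en-1-yl]methyl benzoate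
Conditions: DDQ (2.5 equiv), CH2Cl2/pH 7 phosphate buffer (10:1), 0 °C → rt
Reagents that add atoms: none
Why: Oxidative PMB ether cleavage by DDQ (hydride abstraction at the electron-rich benzylic position, then hydrolysis of the oxocarbenium ion) should leave the benzoate, the TES ethers and the alkene untouched in the buffered two-phase medium.

**Step 12**
Reactants: 18 C2,C5-diol; 15 benzoyl chloride
Product: 19 [(1S,2S,5S,6S)-2,5-bis(benzoyloxy)-1,6-bis[(triethylsilyl)oxy]cyclohex-3-en-1-yl]methyl benzoate
Conditions: 15 (3 equiv), pyridine, DMAP (0.2 equiv), CH2Cl2, 0 °C → rt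
Reagents that add atoms: benzoyl chloride 15, O=C(Cl)c1ccccc1
Why: DMAP-catalysed acylation of the two allylic secondary alcohols, the only free hydroxyls of 18, needs no selectivity and retains the configuration at C2 and C5.

**Step 13**
Reactants: 19 tribenzoate bis-TES ether
Product: 20 [(1R,2S,5S,6S)-2,5-bis(benzoyloxy)-1,6-dihydroxycyclohex-3-en-1-yl]methyl benzoate (target)
Conditions: HF·pyridine, THF, 0 °C → rt
Reagents that add atoms: none
Why: Fluoride-driven desilylation; the mildly acidic medium should remove both TES ethers while avoiding the basic conditions under which a benzoate could move from O5 to O6 or from O2 to O1.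

**Compound list**
1 | dimethyl (4R,5R)-2,2-dimethyl-1,3-dioxolane-4,5-dicarboxylate (dimethyl 2,3-O-isopropylidene-L-tartrate) | COC(=O)[C@@H]1OC(C)(C)O[C@H]1C(=O)OC | starting material
2 | vinylmagnesium bromide | C=C[Mg]Br | starting material
3 | (4R,5R)-2,2-dimethyl-1,3-dioxolane-4,5-dicarbaldehyde | O=C[C@@H]1OC(C)(C)O[C@H]1C=O | intermediate
4 | (1S,1'S)-1,1'-[(4S,5S)-2,2-dimethyl-1,3-dioxolane-4,5-diyl]bis(prop-2-en-1-ol) | C=C[C@H](O)[C@@H]1OC(C)(C)O[C@H]1[C@@H](O)C=C | intermediate
5 | 4-methoxybenzyl chloride | COc1ccc(CCl)cc1 | starting material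
6 | (4S,5S)-4,5-bis{(1S)-1-[(4-methoxybenzyl)oxy]prop-2-en-1-yl}-2,2-dimethyl-1,3-dioxolane | C=C[C@H](OCc1ccc(OC)cc1)[C@@H]1OC(C)(C)O[C@H]1[C@@H](OCc1ccc(OC)cc1)C=C | intermediate
7 | (3aS,4S,7S,7aS)-4,7-bis[(4-methoxybenzyl)oxy]-2,2-dimethyl-3a,4,7,7a-tetrahydro-1,3-benzodioxole | CC1(C)O[C@H]2[C@@H](OCc3ccc(OC)cc3)C=C[C@H](OCc3ccc(OC)cc3)[C@@H]2O1 | intermediate
8 | (1R,2R,3S,6S)-3,6-bis[(4-methoxybenzyl)oxy]cyclohex-4-ene-1,2-diol | O[C@H]1[C@@H](OCc2ccc(OC)cc2)C=C[C@H](OCc2ccc(OC)cc2)[C@@H]1O | intermediate
9 | (bromomethyl)chlorodimethylsilane | C[Si](C)(Cl)CBr | starting material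
10 | (1S,2S,5S,6R)-6-{[(bromomethyl)dimethylsilyl]oxy}-2,5-bis[(4-methoxybenzyl)oxy]cyclohex-3-en-1-ol | O[C@H]1[C@@H](OCc2ccc(OC)cc2)C=C[C@H](OCc2ccc(OC)cc2)[C@@H]1O[Si](C)(C)CBr | intermediate
11 | (2S,5S,6S)-6-{[(bromomethyl)dimethylsilyl]oxy}-2,5-bis[(4-methoxybenzyl)oxy]cyclohex-3-en-1-one | O=C1[C@@H](OCc2ccc(OC)cc2)C=C[C@H](OCc2ccc(OC)cc2)[C@@H]1O[Si](C)(C)CBr | intermediate
12 | diiodosamarium derivative of 11 with C7–Sm in place of C7–Br | O=C1[C@@H](OCc2ccc(OC)cc2)C=C[C@H](OCc2ccc(OC)cc2)[C@@H]1O[Si](C)(C)C[Sm](I)I | intermediate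
13 | (3aS,4S,7S,7aS)-4,7-bis[(4-methoxybenzyl)oxy]-2,2-dimethyl-2,3,3a,4,7,7a-hexahydro-1,2-benzoxasilol-3a-ol | C[Si]2(C)C[C@]1(O)[C@@H](OCc3ccc(OC)cc3)C=C[C@H](OCc3ccc(OC)cc3)[C@@H]1O2 | intermediate
14 | (1R,2S,3S,6S)-1-(hydroxymethyl)-3,6-bis[(4-methoxybenzyl)oxy]cyclohex-4-ene-1,2-diol | OC[C@]1(O)[C@@H](OCc2ccc(OC)cc2)C=C[C@H](OCc2ccc(OC)cc2)[C@@H]1O | intermediate
15 | benzoyl chloride | O=C(Cl)c1ccccc1 | starting material
16 | [(1R,2S,5S,6S)-1,6-dihydroxy-2,5-bis[(4-methoxybenzyl)oxy]cyclohex-3-en-1-yl]methyl benzoate | O=C(OC[C@]1(O)[C@@H](OCc2ccc(OC)cc2)C=C[C@H](OCc2ccc(OC)cc2)[C@@H]1O)c1ccccc1 | intermediate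
17 | [(1S,2S,5S,6S)-2,5-bis[(4-methoxybenzyl)oxy]-1,6-bis[(triethylsilyl)oxy]cyclohex-3-en-1-yl]methyl benzoate | O=C(OC[C@]1(O[Si](CC)(CC)CC)[C@@H](OCc2ccc(OC)cc2)C=C[C@H](OCc2ccc(OC)cc2)[C@@H]1O[Si](CC)(CC)CC)c1ccccc1 | intermediate
18 | [(1S,2S,5S,6S)-2,5-dihydroxy-1,6-bis[(triethylsilyl)oxy]cyclohex-3-en-1-yl]methyl benzoate | O=C(OC[C@]1(O[Si](CC)(CC)CC)[C@@H](O)C=C[C@H](O)[C@@H]1O[Si](CC)(CC)CC)c1ccccc1 | intermediate
19 | [(1S,2S,5S,6S)-2,5-bis(benzoyloxy)-1,6-bis[(triethylsilyl)oxy]cyclohex-3-en-1-yl]methyl benzoate | O=C(OC[C@]1(O[Si](CC)(CC)CC)[C@@H](OC(=O)c2ccccc2)C=C[C@H](OC(=O)c2ccccc2)[C@@H]1O[Si](CC)(CC)CC)c1ccccc1 | intermediate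
20 | [(1R,2S,5S,6S)-2,5-bis(benzoyloxy)-1,6-dihydroxycyclohex-3-en-1-yl]methyl benzoate | O=C(OC[C@]1(O)[C@@H](OC(=O)c2ccccc2)C=C[C@H](OC(=O)c2ccccc2)[C@@H]1O)c1ccccc1 | target

Total step count: 13. Longest linear sequence: 13 steps (1 → 20); compounds 2, 5, 9 and 15 are bought.

**Steps most likely to fail**

Step 7. Electron transfer to the doubly α-oxygenated carbonyl may outrun reduction of the C–Br bond, so that the ketyl expels the oxygen substituent at C2 or C6. The carbanion may also be protonated before it closes the ring, or silicon may be lost by Peterson elimination after the addition.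
- The fallback gives up the tether and uses the methylenation and dihydroxylation sequence known for branched cyclitols.
- It sets out from 8, which is monosilylated (TBSCl, imidazole, DMF) to the O6 tert-butyldimethylsilyl ether F1.
- F1 is oxidised with Dess–Martin periodinane to the ketone F2.
- F2 is methylenated with the non-basic Cp2TiMe2 (toluene, 70 °C, Petasis methylenation) to the exocyclic alkene F3.
- Catalytic OsO4 with N-methylmorpholine N-oxide should dihydroxylate the 1,1-disubstituted C1=C7 bond in preference to the ring alkene, which is shielded on both faces by its allylic ethers.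
- Attack should come from the face opposite the pseudoaxial O6 silyl ether, giving the C1,C7-diol F4 with O1 trans to O6.
- Bu4NF then removes the silyl ether, and the sequence comes back to the route at 14.

Step 6. The new ketone may enolise toward C2 or C6 and lose the C5 alkoxide, which leads on to aromatisation. The labile silyl ether may also be lost during oxidation or on silica.
- The fallback reverses the order, so that the silyl ether is attached last. It sets out from 8.
- Bu2SnO (toluene, reflux, removal of water) gives the dibutylstannylene acetal F5.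
- Brominolysis (Br2 titrated in, CH2Cl2, 4 Å molecular sieves, 0 °C) oxidises one of the two equivalent C–O–Sn positions and stops at the α-hydroxy ketone F6.
- Silylation of F6 with 9 and imidazole at −20 °C comes back to the route at 11, which goes unpurified into step 7.

Step 1. The facial bias may be too weak in one or both vinyl transfers, or the esters may be reduced past the aldehyde stage. Either process erodes the supply of the C2-symmetric anti,anti isomer.
- The fallback sets C2 and C5 by hydride delivery instead of carbon delivery. It sets out from 1.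
- MeNH(OMe)·HCl with i-PrMgCl gives the bis-Weinreb amide F7.
- Compound 2 converts F7 into the bis(vinyl ketone) F8 (Weinreb ketone synthesis, acidic quench).
- Zn(BH4)2 in Et2O at −78 °C performs a chelation-controlled 1,2-reduction through the chelate of zinc with the carbonyl oxygen and the α-dioxolane oxygen. This should give the anti relationship at both ends and comes back to the route at 4.

**Further compounds**
F1 | step 7 | O6 tert-butyldimethylsilyl ether of 8 | O[C@H]1[C@@H](OCc2ccc(OC)cc2)C=C[C@H](OCc2ccc(OC)cc2)[C@@H]1O[Si](C)(C)C(C)(C)C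
F2 | step 7 | C1 ketone with O6 tert-butyldimethylsilyl ether | O=C1[C@@H](OCc2ccc(OC)cc2)C=C[C@H](OCc2ccc(OC)cc2)[C@@H]1O[Si](C)(C)C(C)(C)C
F3 | step 7 | exocyclic C1=C7 alkene with O6 tert-butyldimethylsilyl ether | C=C1[C@@H](OCc2ccc(OC)cc2)C=C[C@H](OCc2ccc(OC)cc2)[C@@H]1O[Si](C)(C)C(C)(C)C
F4 | step 7 | C1,C7-diol with O6 tert-butyldimethylsilyl ether | OC[C@]1(O)[C@@H](OCc2ccc(OC)cc2)C=C[C@H](OCc2ccc(OC)cc2)[C@@H]1O[Si](C)(C)C(C)(C)C
F5 | step 6 | O1,O6-dibutylstannylene acetal of 8 | CCCC[Sn]1(CCCC)O[C@H]2[C@@H](OCc3ccc(OC)cc3)C=C[C@H](OCc3ccc(OC)cc3)[C@@H]2O1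
F6 | step 6 | (2S,5S,6S)-6-hydroxy-2,5-bis[(4-methoxybenzyl)oxy]cyclohex-3-en-1-one | O=C1[C@@H](OCc2ccc(OC)cc2)C=C[C@H](OCc2ccc(OC)cc2)[C@@H]1O
F7 | step 1 | (4R,5R)-N,N'-dimethoxy-N,N',2,2-tetramethyl-1,3-dioxolane-4,5-dicarboxamide | CON(C)C(=O)[C@@H]1OC(C)(C)O[C@H]1C(=O)N(C)OC
F8 | step 1 | 1,1'-[(4R,5R)-2,2-dimethyl-1,3-dioxolane-4,5-diyl]bis(prop-2-en-1-one) | C=CC(=O)[C@@H]1OC(C)(C)O[C@H]1C(=O)C=C
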